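The readings come from a simulation from invented constants, and the scatter is random.

Watch the catalyst.

| setting | autumn | summer | flask |
|---|---|---|---|
| E | 0.37 M | 1.5 M | 0.74 M |
| Z | 0.814 M | 0.814 M | 0.814 M |
| L | 0.74 mM | 0.74 mM | 0.74 mM |
| remark | run made earlier | run made earlier |  |
| time |  |  | 20 min |

- autumn (time / min: Q / %, E / %): 2.00: 2.8, 97.3; 4.00: 4.1, 95.4; 6.00: 5.3, 94.3; 8.00: 6.9, 93.5; 10.0: 7.4, 92.8; 12.0: 7.6, 92.0
- summer (time / min: Q / %, E / %): 2.00: 2.3, 97.8; 4.00: 2.9, 96.5; 6.00: 3.8, 95.5; 8.00: 4.6, 95.3; 10.0: 4.4, 95.0; 12.0: 5.1, 94.7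

(readings scatter by 0.3 percentage points)

- what may be going on: Z <-> G; 2 L -> D; E + L -> X; E + Z + L -> L + Q

- where most of what was charged as E, at 20 min is found (Q / E)
- the largest share itself, whichever of these holds it, in percent of the E charged

I followed one molecule of L, which at each fork either turns an E and a Z into Q and comes back, or is lost to D or X, and I counted its turns. At 12.0 min the autumn run had made 38.0 Q per L charged and the summer run 103, so the count grew as E to the power 0.715, which put the flask at 62.4. From 8.00 min to 12.0 min the autumn run gained 9.21 % of its count, a step of 0.7 percentage points between two readings that each scatter by 0.3 points, so the pace was a rough one, and that pace held on to 20 min lifted the flask to 73.9: this count, Q made per L charged, is the turnover number N, and it left me E at 92.6 %.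

The forecast said “E remains dominant”: E, 92.5 %, within 90.5 % to 94.5 %.

The flask held E at 92.1 % and Q at 7.81 %, so N was 78.1 against my 73.9, with L down to 15.0 %, D at 26.8 % and X at 58.2 %.

    Z ⇌ G (K = 1.40, k = 0.0870 min⁻¹)
    2 L → D (k = 41.0 M⁻¹ min⁻¹)
    E + L → X (k = 0.100 M⁻¹ min⁻¹)
    E + Z + L → L + Q (k = 25.0 M⁻² min⁻¹)

Z stands in the turn and in neither loss of L, so the odds at each fork go with Z. For the neighbour flask charged with 1.4 M of Z, I multiplied my N by 1.72, which gave 127 turns and Q at 12.7 %. That neighbour flask kept 41.1 % of its Z, as the first flask kept 41 %, and stood at Q 13.2 %.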